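C1 = C(OH)(CH2OBz), C2 = CH(OAc), C3 = CH(OBz), C4=C5 the alkene, C6 = CH(OH), C7 = the exocyclic CH2. Retrosynthetic cuts in order: C6–OH back to a C6 ketone (enone C4=C5–C6=O); O2–Ac; O1/O2 tied into a dioxolane; C1–C7 (aldol retron O=C6–C1–C7–O, C7 = formaldehyde) together with O7–Bz; O3–Bz; the C6=O/C3–OH pair back to an O–O bridge; the two C–O bonds of that bridge back to singlet oxygen and a diene.
Enabling feature: in the cyclohexenone ring C1 is the only enolisable carbon (C5 is vinylic). It lies α to C6 and belongs to the dioxolane ring O1–C1–C2–O2, which holds the C2–O2 bond near the nodal plane of the dienolate (no β-elimination, no aromatisation) and lets C1 re-pyramidalise only to the cis-fused bicycle.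
Forward order: the carbocycle is bought as meso cis-1,2-dihydrocatechol. The dioxolane goes on (step 1), the peroxide bridge goes on and is opened (steps 2–3), C7 is joined (step 5), the dioxolane comes off (step 6), and the ketone helper is removed by reduction (step 8). C1–C7 is the only C–C bond made.
Stereochemistry: the anti [4+2] addition of singlet oxygen sets C3 and C6 relative to C1/C2 in one event. A catalytic desymmetrising Kornblum–DeLaMare rearrangement sets the absolute configuration. C1 is erased and rebuilt under control of C2; C6 is erased and rebuilt under control of the C1 hydroxyl.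

Key step: step 5

Assumption: the quinidine-derived catalyst of step 3 is taken to abstract the bridgehead hydrogen at the later C6. Should the sense be opposite, the quinine-derived pseudoenantiomer (9-O-acetylcupreine) is used instead.

Step 1
Reactants: 1 cis-1,2-dihydrocatechol (meso-(1R,2S)-cyclohexa-3,5-diene-1,2-diol)
Product: 2 meso-(3aR,7aS)-2,2-dimethyl-3a,7a-dihydro-1,3-benzodioxole (diene acetonide)
Conditions: Me2C(OMe)2, p-TsOH (cat.), CH2Cl2, 0 °C → rt
Reagents that add atoms: 2,2-dimethoxypropane, COC(C)(C)OC
Why: Acid-catalysed transketalisation of a cis-1,2-diol gives the cis-fused dioxolane without touching C1 or C2, and catalytic acid at low temperature should limit dehydration of the diene diol to phenol.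

Step 2
Reactants: 2 diene acetonide
Product: 3 meso endoperoxide (7,8-isopropylidenedioxy-2,3-dioxabicyclo[2.2.2]oct-5-ene, O–O bridge anti to the dioxolane)
Conditions: O2, tetraphenylporphyrin (cat.), visible light, CH2Cl2, 0 °C
Reagents that add atoms: dioxygen, O=O
Why: The suprafacial [4+2] cycloaddition of singlet oxygen should occur on the diene face opposite to the dioxolane, so C3–O and C6–O are set cis to each other and trans to O1/O2 in one event, leaving C4=C5 in place.

Step 3
Reactants: 3 meso endoperoxide
Product: 4 (3aS,7R,7aS)-7-hydroxy-2,2-dimethyl-7,7a-dihydro-1,3-benzodioxol-4(3aH)-one (γ-hydroxy enone)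
Conditions: 9-O-acetylcupreidine (10 mol %, made from quinidine), CH2Cl2, rt
Reagents that add atoms: none
Why: In this catalytic enantioselective Kornblum–DeLaMare rearrangement the quinuclidine nitrogen removes one of the two enantiotopic bridgehead hydrogens while the 6'-OH binds the peroxide, so the O–O bond breaks, C6 becomes the ketone, C3 keeps its oxygen and configuration, and the desymmetrisation fixes the absolute configuration of C1, C2 and C3.

Step 4
Reactants: 4 γ-hydroxy enone
Product: 5 (3aS,4R,7aS)-2,2-dimethyl-7-oxo-3a,4,7,7a-tetrahydro-1,3-benzodioxol-4-yl benzoate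
Conditions: BzCl, pyridine, DMAP (cat.), CH2Cl2, 0 °C
Reagents that add atoms: benzoyl chloride, O=C(Cl)c1ccccc1
Why: Standard O-acylation of the secondary allylic alcohol installs the final C3 benzoate with retention, and the weak amine base should not enolise the ketone.

Step 5
Reactants: 5 benzoyloxy enone acetonide; 6 formaldehyde (monomer in THF, cracked from commercial paraformaldehyde)
Product: 9 [(3aS,7R,7aS)-7-(benzoyloxy)-2,2-dimethyl-4-oxo-7,7a-dihydro-1,3-benzodioxol-3a(4H)-yl]methyl benzoate, via lithium dienolate 7 (not isolated), via lithium aldolate 8 (not isolated)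
Conditions: LiHMDS, THF, −78 °C; CH2O (THF solution), −78 °C; then BzCl, DMAP (cat.), −78 → −20 °C
Reagents that add atoms: benzoyl chloride, O=C(Cl)c1ccccc1
Why: LiHMDS removes the only enolisable hydrogen of 5 (C1–H; C5 is vinylic) to give the cross-conjugated lithium dienolate 7, C1 of which adds to monomeric formaldehyde, and the primary lithium alkoxide 8 is benzoylated in the same flask, which blocks the retro-aldol path and installs the C7 benzoate. The closest known reaction type is the crossed-aldol hydroxymethylation of α-oxygenated carbonyl compounds held in a 2,3-O-isopropylidene ring (formaldehyde on acetonide-protected aldose lactols and on dioxolane ester enolates), run here as a kinetic α'-enolate aldol of a cyclohexenone. No ring is closed. The new quaternary stereocentre C1 is controlled by C2 through the dioxolane: the flattened cyclohexenone tolerates only a cis-fused dioxolane and the acetal carbon with its upper methyl group leans over the O2 face, so formaldehyde should enter on the face of C2–H and O1 stays cis to O2 (overall retention at C1, C7 cis to O3). The step needs C1- over C3-deprotonation, survival of the dienolate and C- over O-attack: kinetic base at −78 °C favours the α' position, the five-membered ring holds the C2–O2 bond near the nodal plane of the π system so that β-elimination and aromatisation are stereoelectronically disfavoured, and formaldehyde reacts at the carbon of lithium enolates. A benzoyl shift from O3 to O7 in 8 would be harmless, because benzoyl chloride re-acylates whichever oxygen is free.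

Step 6
Reactants: 9 dibenzoate enone acetonide
Product: 10 [(1S,5R,6S)-5-(benzoyloxy)-1,6-dihydroxy-2-oxocyclohex-3-en-1-yl]methyl benzoate
Conditions: TFA/H2O (9:1), CH2Cl2, 0 °C → rt
Reagents that add atoms: none
Why: Acid-catalysed acetal hydrolysis frees O1 and O2 without touching a stereocentre, the esters survive, and the C3–O bond should not ionise because its allyl system is part of an electron-poor enone.

Step 7
Reactants: 10 diol enone
Product: 11 [(1S,5R,6S)-6-acetoxy-5-(benzoyloxy)-1-hydroxy-2-oxocyclohex-3-en-1-yl]methyl benzoate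
Conditions: Ac2O, pyridine, CH2Cl2, 0 °C
Reagents that add atoms: acetic anhydride, CC(=O)OC(C)=O
Why: Chemoselective acylation takes the secondary C2–OH in preference to the tertiary C1–OH, and no third hydroxyl competes because C6 is still a ketone.

Step 8
Reactants: 11 acetoxy enone
Product: 12 HY-N2634, [(1R,2S,5R,6S)-6-acetoxy-5-(benzoyloxy)-1,2-dihydroxycyclohex-3-en-1-yl]methyl benzoate
Conditions: Me4NBH(OAc)3, MeCN/AcOH (1:1), −30 °C
Reagents that add atoms: none
Why: In this hydroxyl-directed (Saksena–Evans) reduction the C1–OH exchanges onto boron and delivers hydride to the C6 carbonyl on its own face, which should give the trans-1,2-diol (C6–OH cis to C7), while undirected enones and esters are inert to the reagent and the acidic medium suppresses acyl migration.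

Compound list
1 | cis-1,2-dihydrocatechol, meso-(1R,2S)-cyclohexa-3,5-diene-1,2-diol | O[C@H]1[C@@H](O)C=CC=C1 | starting material
2 | meso-(3aR,7aS)-2,2-dimethyl-3a,7a-dihydro-1,3-benzodioxole | CC1(C)O[C@@H]2C=CC=C[C@@H]2O1 | intermediate
3 | meso endoperoxide, 7,8-isopropylidenedioxy-2,3-dioxabicyclo[2.2.2]oct-5-ene, O–O bridge anti to the dioxolane | CC1(C)O[C@@H]2[C@@H]3C=C[C@@H](OO3)[C@@H]2O1 | intermediate
4 | (3aS,7R,7aS)-7-hydroxy-2,2-dimethyl-7,7a-dihydro-1,3-benzodioxol-4(3aH)-one | CC1(C)O[C@@H]2C(=O)C=C[C@@H](O)[C@@H]2O1 | intermediate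
5 | (3aS,4R,7aS)-2,2-dimethyl-7-oxo-3a,4,7,7a-tetrahydro-1,3-benzodioxol-4-yl benzoate | CC1(C)O[C@@H]2C(=O)C=C[C@@H](OC(=O)c3ccccc3)[C@@H]2O1 | intermediate
6 | formaldehyde (monomer from commercial paraformaldehyde) | C=O | starting material
7 | lithium dienolate of 5 (C1=C6–OLi, not isolated) | CC1(C)OC2=C(O[Li])C=C[C@@H](OC(=O)c3ccccc3)[C@@H]2O1 | intermediate
8 | lithium aldolate (C7–OLi, not isolated) | CC1(C)O[C@]2(CO[Li])C(=O)C=C[C@@H](OC(=O)c3ccccc3)[C@@H]2O1 | intermediate
9 | [(3aS,7R,7aS)-7-(benzoyloxy)-2,2-dimethyl-4-oxo-7,7a-dihydro-1,3-benzodioxol-3a(4H)-yl]methyl benzoate | CC1(C)O[C@]2(COC(=O)c3ccccc3)C(=O)C=C[C@@H](OC(=O)c3ccccc3)[C@@H]2O1 | intermediate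
10 | [(1S,5R,6S)-5-(benzoyloxy)-1,6-dihydroxy-2-oxocyclohex-3-en-1-yl]methyl benzoate | O=C1C=C[C@@H](OC(=O)c2ccccc2)[C@H](O)[C@@]1(O)COC(=O)c1ccccc1 | intermediate
11 | [(1S,5R,6S)-6-acetoxy-5-(benzoyloxy)-1-hydroxy-2-oxocyclohex-3-en-1-yl]methyl benzoate | O=C1C=C[C@@H](OC(=O)c2ccccc2)[C@H](OC(C)=O)[C@@]1(O)COC(=O)c1ccccc1 | intermediate
12 | HY-N2634, [(1R,2S,5R,6S)-6-acetoxy-5-(benzoyloxy)-1,2-dihydroxycyclohex-3-en-1-yl]methyl benzoate | CC(=O)O[C@H]1[C@H](OC(=O)c2ccccc2)C=C[C@H](O)[C@]1(O)COC(=O)c1ccccc1 | target

Total step count: 8. Longest linear sequence: 8.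

Steps most likely to fail

Step 5. Three things may go wrong.
- The dienolate may collapse by loss of O2 and aromatise.
- It may be deprotonated at C3 instead of C1, or take up the C3 benzoyl group at C1.
- Formaldehyde may enter on the wrong face.

The fallback avoids the strongly basic enolate and sets out from 5. Soft enolisation (TBSOTf, Et3N, CH2Cl2, −78 → 0 °C) should give the isolable tert-butyldimethylsilyl dienol ether F1. A scandium triflate-catalysed Mukaiyama-type hydroxymethylation with aqueous formaldehyde (THF/H2O, 0 °C) should convert it into the hydroxymethyl ketone F2. Benzoylation (BzCl, pyridine) returns to the route at 9.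

Step 8. Ligand exchange at the hindered tertiary C1–OH may be slow. In that case either nothing happens or undirected hydride attack anti to the C1–O bond leads to the wrong configuration at C6. Acetyl migration is a further risk. The fallback replaces direction by inversion and sets out from 9.
- Luche reduction (NaBH4, CeCl3·7H2O, MeOH, −78 °C) should attack anti to the dioxolane and give the 6-epi allylic alcohol F3.
- Mitsunobu reaction with chloroacetic acid (PPh3, DIAD, toluene) should give the inverted C6 chloroacetate F4.
- TFA/H2O should give the C1,C2-diol chloroacetate F5.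
- Ac2O/pyridine should give the C2 acetate chloroacetate F6.
- Selective removal of the chloroacetyl group (thiourea, NaHCO3, EtOH) comes back to the route at 12.

Step 3. Discrimination between the two enantiotopic bridgehead hydrogens may be poor for this acetonide-bearing peroxide, or the γ-hydroxy enone may isomerise further to a 1,4-dione. The fallback moves the desymmetrisation to an enzyme and sets out from 3.
- Thiourea reduction (MeOH, rt) should give the meso enediol acetonide F7.
- Lipase-catalysed acylation with vinyl acetate is expected to take place at the (R)-carbinol C3, according to the usual size rule for secondary alcohols, and should give the monoacetate F8.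
- Oxidation of the remaining allylic alcohol (MnO2 or Dess–Martin periodinane) should give the acetoxy enone F9.
- Enzymatic hydrolysis of the acetate (lipase, pH 7 buffer) comes back to the route at 4.

Further compounds
F1 | step 5 | tert-butyldimethylsilyl dienol ether of 5 (C1=C6–OTBS) | CC1(C)OC2=C(O[Si](C)(C)C(C)(C)C)C=C[C@@H](OC(=O)c3ccccc3)[C@@H]2O1
F2 | step 5 | hydroxymethyl ketone (C7–OH analogue of 9) | CC1(C)O[C@]2(CO)C(=O)C=C[C@@H](OC(=O)c3ccccc3)[C@@H]2O1
F3 | step 8 | 6-epi allylic alcohol (C6–OH cis to the dioxolane oxygens) | CC1(C)O[C@]2(COC(=O)c3ccccc3)[C@H](O)C=C[C@@H](OC(=O)c3ccccc3)[C@@H]2O1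
F4 | step 8 | inverted C6 chloroacetate (C6–O trans to the dioxolane oxygens) | CC1(C)O[C@]2(COC(=O)c3ccccc3)[C@@H](OC(=O)CCl)C=C[C@@H](OC(=O)c3ccccc3)[C@@H]2O1
F5 | step 8 | C1,C2-diol chloroacetate | O=C(CCl)O[C@H]1C=C[C@@H](OC(=O)c2ccccc2)[C@H](O)[C@@]1(O)COC(=O)c1ccccc1
F6 | step 8 | C2 acetate chloroacetate | O=C(CCl)O[C@H]1C=C[C@@H](OC(=O)c2ccccc2)[C@H](OC(C)=O)[C@@]1(O)COC(=O)c1ccccc1
F7 | step 3 | meso enediol acetonide (C3–OH and C6–OH cis, both trans to the dioxolane) | CC1(C)O[C@@H]2[C@@H](O)C=C[C@@H](O)[C@@H]2O1
F8 | step 3 | monoacetate (C3–OAc, C6–OH) | CC1(C)O[C@@H]2[C@@H](O)C=C[C@@H](OC(C)=O)[C@@H]2O1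
F9 | step 3 | acetoxy enone (C3–OAc analogue of 5) | CC1(C)O[C@@H]2C(=O)C=C[C@@H](OC(C)=O)[C@@H]2O1
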